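## The problem

The target 30 is a cembrane-type 14-membered carbocycle whose only second ring is the C6–C7 oxirane. With the ring numbered from the acetoxy carbon (C1) to C14, it carries a tetrasubstituted isopropylidene at C4 conjugated with the C5 ketone, a trans-epoxide at C6/C7 (6R,7S), an E-trisubstituted C10=C11 olefin, an allylic carbinol at C12 (R) and a tertiary acetate at C1 (R). In the text below C15 is the branch carbon on C4 and C16 is its methyl that is oxygenated in the open-chain series.

The 14-membered ring has to be closed without any conformational bias, and the two trisubstituted olefins (C10=C11, and C6=C7 as the epoxide precursor) must be made with defined geometry. The four stereocentres fall into three groups (C1; C6/C7; C12) that are too far apart in a flexible ring to control one another. Each therefore needs its own source: C1 from the chiral pool, C12 from a catalyst, the epoxide from a reagent. The only relay that can be trusted is local, a C5 carbinol directing oxygen onto C6=C7.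

The epoxy ketone will not survive nucleophiles, strong base or Lewis acid. The tertiary acetate will not survive organometallics or hydride. The isopropylidene ketone is the conjugated isomer of an isopropenyl ketone. These groups must therefore appear late.

The feature that opens the problem is the C4–C5–C6 array. At lower oxidation level, a C4 carrying an unsaturated three-carbon branch, next to an oxygenated C5, next to an sp carbon C6, is the homoallylic propargylic alcohol that a [2,3]-Wittig shift of an allyl propargyl ether delivers. The carbocycle can thus be reached by contracting a 17-membered cyclic ether that is closed through an easy C–O bond.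

## Retrosynthesis

**Late functional groups (30 ← 29 ← 28 ← 27).** The C12 silyl ether is removed last, the C1 acetate is put on just before that, and the isopropylidene is taken back to the isopropenyl ketone 27. No skeletal bond is cut. The acetate cannot precede any hydride, organolithium or cuprate step, and C12 must stay masked while C5 is oxidised and C1 is acylated. The forward reactions are a base-mediated olefin shift into conjugation, acylation of a linalool-type tertiary alcohol and a fluoride desilylation.

**Epoxide (27 ← 26 ← 25).** The two C–O bonds of the oxirane are cut and the C5 ketone is taken back to a carbinol, giving dienol 25. Nucleophilic epoxidation of a C5 enone has no reliable absolute control in a macrocycle; a Sharpless epoxidation directed by C5–OH puts the face under tartrate control. The isopropenyl group is deliberately kept unconjugated here so that C5–OH has only one allylic olefin. The forward reaction needs the C5 configuration matched to the tartrate, after which C5 is oxidised away.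

**C7 methyl (25 ← 24 ← 22).** The C7–CH3 bond is cut and the E olefin is taken back to the C6≡C7 alkyne of 22. The C5 hydroxyl directs a trans-hydroalumination that puts the metal on the distal carbon C7, which is where the methyl must go. Hydroxyl-directed trans-hydrostannation would put the metal on C6 and is therefore not used. Iodide 24 and a methyl cuprate complete the olefin with retention.

**Key disconnection (22 ← 21).** The C4–C5 bond is cut and the C5 oxygen is reconnected to C16, which turns the 14-membered propargylic alcohol 22 into the 17-membered (E)-allyl propargyl ether 21. This exchanges a C–C macrocyclisation for a C–O one followed by a sigmatropic contraction, and it creates exactly the functional pattern (C5–OH, alkyne, isopropenyl) that the three preceding paragraphs consume. The forward reaction must deprotonate at C5 and not at C16, and must deliver the (5S) carbinol.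

**Ether ring (21 ← 20 ← 19 ← 18 ← 15).** The O–C5 bond is cut (Williamson), then the C5–C6 bond (acetylide plus formaldehyde), leading to terminal alkyne 15. The alternative polarity, propargylic alkoxide on an allylic chloride, would need the two primary hydroxyls to be told apart by extra protecting-group steps. Introducing C5 late on a terminal alkyne gives that differentiation for free. The forward sequence needs a PMB ether on O16 that survives base and is removed oxidatively beside a propargylic bromide.

**C12–C13 bond (15 ← 14 ← 13 ← 11 + 4).** Cutting C12–C13 divides the chain into enal 4 and the linalool-derived iodide 11 and makes C12 the product of a catalytic asymmetric alkylzinc addition. Cutting C11–C12 instead would require an alkenyl metal that contains the alkyne. The tertiary hydroxyl is masked as a TMS ether and the alkyne as its C-silyl derivative; both are released in one methanolysis (14 → 15).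

**Fragments (11 ← 10 ← 8 ← 7 ← 6 ← 5; 4 ← 2 ← 1 + 3).** Iodide 11 comes from (R)-linalool 5, which supplies C1 with its configuration, by allylic oxidation of the E-methyl (6), protection (7, 8), and hydroboration/iodination of the vinyl group (10, 11). Enal 4 comes from silylated pentynol 1 by oxidation to 2 and Wittig reaction with the formyl ylide 3, which sets the C10=C11 geometry.

## Roads not taken

**Alternative 1: Darzens macrocyclisation.**
- Cut: C6–C7 and the C6–O bond of the epoxide.
- Key step: the enolate of an acyclic C5/C6 chloromethyl ketone A2 adds to its C7 methyl ketone, and the alkoxide closes the epoxide to give A1.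
- Merits: ring and epoxide form in one operation, and A1 is constitutionally the penultimate compound 29 of the chosen route. The endgame is therefore shorter, with no C5 carbinol detour and no olefin isomerisation. In step economy after ring closure this road is better.
- Weak points: the acceptor is an enolisable methyl ketone; the chloro ketone has competing γ-hydrogens on the isopropylidene; the tertiary acetate must face an enolate base. C6 and C7 are both created during a macrocyclisation, with only the remote C1 and C12 to bias cis/trans and absolute configuration.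
- Comparison: the chosen plan pays seven steps after ring formation. In return the epoxide configuration is set by a reagent on an olefin of defined geometry, and the fragile groups never see a strong base.

**Alternative 2: Ring-closing alkyne metathesis.**
- Cut: C10–C11, as a triple bond.
- Key step: a molybdenum alkylidyne closes diyne A4 to cycloalkyne A3 with loss of 2-butyne. Hydroxyl-directed trans-hydrostannation then puts tin on C11 (proximal to C12–OH, the correct carbon), and methylation gives the E olefin.
- Merits: this is the most reliable ring closure of the four options for a 14-membered ring, and the olefin geometry is set cleanly after closure. In these two respects it is better than the chosen plan.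
- Weak points: A4 must already contain the complete epoxy ketone, isopropylidene and tertiary acetate, so every stereocentre and all the sensitive functionality are built acyclically and carried through the metathesis. The alkylidyne must tolerate a free propargylic alcohol next to the reacting alkyne. The tin hydride step meets an enone and an epoxy ketone.
- Comparison: the chosen plan closes its ring on a robust polyether/silyl ether substrate from inexpensive chiral-pool material and introduces the epoxy ketone only at the end.

**Alternative 3: B-alkyl Suzuki macrocyclisation.**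
- Cut: C3–C4.
- Key step: 9-BBN hydroborates the C2=C3 vinyl group of A6, and palladium couples the C3 borane with the C4 alkenyl bromide to give A5.
- Merits: the epoxide is set by a Sharpless reaction on an acyclic allylic alcohol, where the method is most reliable, and the isopropylidene is present from the start. These are real advantages over an epoxidation in the macrocycle and a late isomerisation.
- Weak points: the bromide is a fully substituted alkenyl bromide flanked by a silyloxy carbon, so oxidative addition and reductive elimination to a tetrasubstituted olefin must both succeed during a macrocyclisation. The basic aqueous coupling medium meets an epoxide and a tertiary acetate. Three further steps (TES removal, oxidation, TBS removal) follow.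
- Comparison: the chosen plan closes its ring by a Williamson reaction and a sigmatropic shift, both with precedent in this ring size, and avoids a hindered sp3–sp2 macrocoupling.

Key step: step 15

Assumption: lithium bis(1-phenylethyl)amide is used as whichever antipode leads to the (5S) carbinol in step 15.
Assumption: (R)-linalool of high enantiomeric purity is used, since C1 is never corrected later.

## Steps

Step 1
Reactants: 1 5-(trimethylsilyl)pent-4-yn-1-ol
Product: 2 5-(trimethylsilyl)pent-4-ynal
Conditions: TEMPO (cat.), PhI(OAc)2, CH2Cl2, 23 °C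
Reagents that add atoms: none
Why: TEMPO/iodine(III) oxidation of a primary alcohol stops at the aldehyde and leaves the C-silylated alkyne untouched.

Step 2
Reactants: 2 5-(trimethylsilyl)pent-4-ynal; 3 2-(triphenylphosphoranylidene)propanal
Product: 4 (2E)-2-methyl-7-(trimethylsilyl)hept-2-en-6-ynal
Conditions: toluene, 90 °C
Reagents that add atoms: none
Why: Wittig olefination with the formyl-stabilised ylide gives the E 2-methyl enal; the product is less electrophilic than 2, so a second homologation should be slow.

Step 3
Reactants: 5 (R)-linalool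
Product: 6 (2E,6R)-2,6-dimethylocta-2,7-diene-1,6-diol
Conditions: SeO2 (cat.), t-BuOOH, salicylic acid (cat.), CH2Cl2, 23 °C
Reagents that add atoms: tert-butyl hydroperoxide, CC(C)(C)OO
Why: Selenium dioxide allylic oxidation (ene reaction, then [2,3] shift) selects the E-methyl of the trisubstituted olefin; the stereocentre is not involved.

Step 4
Reactants: 6 (2E,6R)-2,6-dimethylocta-2,7-diene-1,6-diol
Product: 7 (3R,6E)-8-[(4-methoxybenzyl)oxy]-3,7-dimethylocta-1,6-dien-3-ol
Conditions: NaH (1 equiv), PMBCl, n-Bu4NI (cat.), THF/DMF, 0 °C
Reagents that add atoms: 4-methoxybenzyl chloride, COc1ccc(CCl)cc1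
Why: Williamson etherification; with one equivalent of hydride the primary allylic alkoxide forms and reacts in preference to the hindered tertiary one.

Step 5
Reactants: 7 (3R,6E)-8-[(4-methoxybenzyl)oxy]-3,7-dimethylocta-1,6-dien-3-ol
Product: 8 (3R,6E)-8-[(4-methoxybenzyl)oxy]-3,7-dimethyl-3-[(trimethylsilyl)oxy]octa-1,6-diene
Conditions: TMSCl, imidazole, DMF, 23 °C
Reagents that add atoms: chlorotrimethylsilane, C[Si](C)(C)Cl
Why: Silylation removes the only acidic hydrogen before the organozinc chemistry; TMS is chosen because it is cleaved together with the alkynyl silane in step 10.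

Step 6
Reactants: 8 (3R,6E)-8-[(4-methoxybenzyl)oxy]-3,7-dimethyl-3-[(trimethylsilyl)oxy]octa-1,6-diene
Product: 10 (3R,6E)-8-[(4-methoxybenzyl)oxy]-3,7-dimethyl-3-[(trimethylsilyl)oxy]oct-6-en-1-ol, via B-alkyl-9-BBN adduct 9 (not isolated)
Conditions: 9-BBN, THF, 0 → 23 °C; then H2O2, aq. NaOH, 0 °C
Reagents that add atoms: hydrogen peroxide, OO
Why: Hydroboration–oxidation; 9-BBN discriminates strongly between the monosubstituted vinyl group and the trisubstituted olefin and places boron on the terminal carbon (C13).

Step 7
Reactants: 10 (3R,6E)-8-[(4-methoxybenzyl)oxy]-3,7-dimethyl-3-[(trimethylsilyl)oxy]oct-6-en-1-ol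
Product: 11 (3R,6E)-1-iodo-8-[(4-methoxybenzyl)oxy]-3,7-dimethyl-3-[(trimethylsilyl)oxy]oct-6-ene
Conditions: I2, PPh3, imidazole, CH2Cl2, 0 °C
Reagents that add atoms: iodine, II
Why: Appel-type iodination of the primary alcohol; the imidazole buffer protects the silyl and PMB ethers.

Step 8
Reactants: 11 (3R,6E)-1-iodo-8-[(4-methoxybenzyl)oxy]-3,7-dimethyl-3-[(trimethylsilyl)oxy]oct-6-ene (excess); 4 (2E)-2-methyl-7-(trimethylsilyl)hept-2-en-6-ynal
Product: 13 open-chain (12R)-allylic alcohol (C1 OTMS, O16 PMB, alkyne C-silylated), via dialkylzinc 12 (not isolated)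
Conditions: Et2Zn, CuI (cat.), 50 °C, then evaporate; Ti(OiPr)4, (1S,2S)-1,2-bis(trifluoromethanesulfonamido)cyclohexane (cat.), 4, toluene, −20 °C
Reagents that add atoms: none
Why: Iodine–zinc exchange followed by titanium/bis(sulfonamide)-catalysed asymmetric addition of the dialkylzinc to the enal forms C12–C13. The (1S,2S) ligand is the antipode expected to deliver the alkyl group to the Re face of the aldehyde, which gives 12R. Silyl ethers, the PMB ether and the C-silylated alkyne are inert to the zinc reagent.

Step 9
Reactants: 13 open-chain (12R)-allylic alcohol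
Product: 14 C12 tert-butyldimethylsilyl ether of 13
Conditions: TBSCl, imidazole, DMF, 23 °C
Reagents that add atoms: tert-butyldimethylsilyl chloride, CC(C)(C)[Si](C)(C)Cl
Why: Standard silylation of the only free hydroxyl, a secondary allylic one.

Step 10
Reactants: 14 C12 tert-butyldimethylsilyl ether of 13
Product: 15 terminal alkyne with free C1 hydroxyl (C12 OTBS, O16 PMB)
Conditions: K2CO3, MeOH, 23 °C
Reagents that add atoms: none
Why: Methanolysis cleaves the alkynyl C–Si bond and the tertiary O–SiMe3 ether; TBS and PMB ethers are stable to carbonate in methanol.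

Step 11
Reactants: 15 terminal alkyne with free C1 hydroxyl; 16 formaldehyde (as paraformaldehyde)
Product: 18 propargylic alcohol (C5–OH, C1–OH, C12 OTBS, O16 PMB), via dilithium alkoxide acetylide 17 (not isolated)
Conditions: n-BuLi (2.1 equiv), THF, −78 °C; then (CH2O)n, −78 → 23 °C
Reagents that add atoms: none
Why: Hydroxymethylation of a terminal alkyne: two equivalents of base give the alkoxide–acetylide and the acetylide adds to formaldehyde; at −78 °C with no excess base the PMB allyl ether is not metalated.

Step 12
Reactants: 18 propargylic alcohol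
Product: 19 propargylic bromide (C1–OH, C12 OTBS, O16 PMB)
Conditions: CBr4, PPh3, CH2Cl2, 0 °C
Reagents that add atoms: carbon tetrabromide, BrC(Br)(Br)Br
Why: Appel bromination is selective for the primary propargylic alcohol; the tertiary alcohol does not react at 0 °C.

Step 13
Reactants: 19 propargylic bromide
Product: 20 bromo allylic alcohol (C16–OH, C1–OH, C12 OTBS)
Conditions: DDQ, CH2Cl2/pH 7 buffer, 0 °C
Reagents that add atoms: none
Why: Oxidative PMB cleavage under buffered conditions needs neither acid nor nucleophile, so the propargylic bromide, the TBS ether and the olefins are untouched.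

Step 14
Reactants: 20 bromo allylic alcohol
Product: 21 17-membered (E)-allyl propargyl ether (C1–OH, C12 OTBS)
Conditions: NaH, n-Bu4NI (cat.), THF, slow addition to 0.002 M, 23 → 50 °C
Reagents that add atoms: none
Why: Intramolecular Williamson etherification under high dilution: the primary allylic alkoxide displaces the propargylic bromide (SN2) to close the 17-membered ring. The tertiary alkoxide is much less nucleophilic and would have to form a strained 12-membered ether.

Step 15
Reactants: 21 17-membered (E)-allyl propargyl ether
Product: 22 14-membered (4S,5S)-propargylic alcohol with isopropenyl at C4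
Conditions: C2-symmetric LiN[CH(Me)Ph]2 (4 equiv, one enantiomer chosen to deliver 5S, from the amine and n-BuLi), THF, −78 → −20 °C
Reagents that add atoms: none
Why: After the C1 hydroxyl has become its lithium alkoxide, the amide removes one of the two diastereotopic propargylic hydrogens at C5. The α-oxy propargyllithium then adds suprafacially to C4 through a five-membered envelope transition state while the O–C16 bond breaks and the C15=C16 double bond appears. This is a [2,3]-Wittig rearrangement; its closest relatives are the base-induced ring contractions of macrocyclic allyl propargyl ethers to propargylic carbocycles, including chiral-amide variants. The 14-membered carbocycle is closed by transannular C4–C5 bond formation inside the 17-membered ether, a contraction by three atoms in which O, C16 and C15 leave the ring as the hydroxyl and the isopropenyl group. C5 is set by the chiral base, which selects the proton and hence the face of the carbanion that reacts; the remote centres C1 and C12 are not expected to override it. C4 is set relative to C5 by the E geometry of the C4=C15 olefin: with the alkynyl group exo on the envelope, an E olefin gives the anti (4S,5S) arrangement. The step needs deprotonation at C5 and not at the allylic C16, which the sp-hybridised neighbour secures by making the C5 hydrogens the more acidic. It also needs the [2,3] shift to outrun the [1,2] shift, which low temperature favours. Only C5 matters later (step 18); C4 is erased in step 20.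

Step 16
Reactants: 22 14-membered (4S,5S)-propargylic alcohol
Product: 24 (6Z)-7-iodo dienediol, via cyclic alkenylaluminate 23 (not isolated)
Conditions: Red-Al, THF, 0 → 23 °C; then I2, THF, −78 → 0 °C
Reagents that add atoms: iodine, II
Why: Hydroxyl-directed trans-hydroalumination: the C5 alkoxyaluminate delivers hydride to C6 and places aluminium on C7 in a five-membered chelate; iodinolysis with retention gives the (Z)-iodide.

Step 17
Reactants: 24 (6Z)-7-iodo dienediol
Product: 25 (5R,6E)-allylic alcohol with C7 methyl
Conditions: Me2CuLi (excess, from MeLi and CuI), Et2O, 0 °C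
Reagents that add atoms: lithium dimethylcuprate, [Li+].C[Cu-]C
Why: Substitution of the alkenyl iodide by the cuprate with retention gives the E-trisubstituted olefin; the excess covers the two hydroxyl protons.

Step 18
Reactants: 25 (5R,6E)-allylic alcohol
Product: 26 erythro 6,7-epoxy alcohol
Conditions: Ti(OiPr)4, L-(+)-diisopropyl tartrate, t-BuOOH, 4 Å MS, CH2Cl2, −20 °C
Reagents that add atoms: tert-butyl hydroperoxide, CC(C)(C)OO
Why: Sharpless asymmetric epoxidation of a secondary allylic alcohol in the matched sense: L-(+)-tartrate delivers oxygen to the face that gives the C6/C7 configuration of the target, and the (5R) carbinol is the fast-reacting, erythro-giving epimer. Any C5 epimer carried over from step 15 is mismatched and should be left behind. The homoallylic isopropenyl group and the silylated allylic olefin should not be epoxidised.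

Step 19
Reactants: 26 erythro 6,7-epoxy alcohol
Product: 27 6,7-epoxy-5-ketone with isopropenyl at C4
Conditions: Dess–Martin periodinane, NaHCO3, CH2Cl2, 0 → 23 °C
Reagents that add atoms: none
Why: Dess–Martin oxidation of the secondary alcohol under buffered, non-basic conditions keeps the epoxide and the tertiary alcohol intact.

Step 20
Reactants: 27 6,7-epoxy-5-ketone with isopropenyl at C4
Product: 28 isopropylidene epoxy ketone (C1–OH, C12 OTBS)
Conditions: DBU, CH2Cl2, 23 °C
Reagents that add atoms: none
Why: Base-mediated isomerisation of the β,γ-unsaturated ketone into conjugation through the C4 dienolate, which is reprotonated at C16. This erases C4; the oxirane C6–H is not acidic enough to epimerise under an amidine base.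

Step 21
Reactants: 28 isopropylidene epoxy ketone
Product: 29 C1 acetate, C12 TBS ether of the target
Conditions: Ac2O, DMAP, Et3N, CH2Cl2, 23 → 40 °C
Reagents that add atoms: acetic anhydride, CC(=O)OC(C)=O
Why: DMAP-catalysed acylation of a tertiary alcohol of the linalool type; C12 is still silylated, so only C1 is acetylated.

Step 22
Reactants: 29 C1 acetate, C12 TBS ether of the target
Product: 30 CNP0404804.1
Conditions: HF·pyridine, pyridine, THF, 0 → 23 °C
Reagents that add atoms: none
Why: Buffered HF·pyridine cleaves the secondary allylic TBS ether without forming an alkoxide, so neither acetyl migration to C12 nor base damage to the epoxy enone is expected.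

## Compound list

1 | 5-(trimethylsilyl)pent-4-yn-1-ol | C[Si](C)(C)C#CCCCO | starting material
2 | 5-(trimethylsilyl)pent-4-ynal | C[Si](C)(C)C#CCCC=O | intermediate
3 | 2-(triphenylphosphoranylidene)propanal | CC(C=O)=P(c1ccccc1)(c1ccccc1)c1ccccc1 | starting material
4 | (2E)-2-methyl-7-(trimethylsilyl)hept-2-en-6-ynal | C[Si](C)(C)C#CCC/C=C(\C)C=O | intermediate
5 | (R)-linalool, (3R)-3,7-dimethylocta-1,6-dien-3-ol | C=C[C@](C)(O)CCC=C(C)C | starting material
6 | (2E,6R)-2,6-dimethylocta-2,7-diene-1,6-diol | C=C[C@](C)(O)CC/C=C(\C)CO | intermediate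
7 | (3R,6E)-8-[(4-methoxybenzyl)oxy]-3,7-dimethylocta-1,6-dien-3-ol | C=C[C@](C)(O)CC/C=C(\C)COCc1ccc(OC)cc1 | intermediate
8 | (3R,6E)-8-[(4-methoxybenzyl)oxy]-3,7-dimethyl-3-[(trimethylsilyl)oxy]octa-1,6-diene | C=C[C@](C)(O[Si](C)(C)C)CC/C=C(\C)COCc1ccc(OC)cc1 | intermediate
9 | 9-[(3S,6E)-8-[(4-methoxybenzyl)oxy]-3,7-dimethyl-3-[(trimethylsilyl)oxy]oct-6-en-1-yl]-9-borabicyclo[3.3.1]nonane | B1(CC[C@](C)(O[Si](C)(C)C)CC/C=C(\C)COCc2ccc(OC)cc2)C2CCCC1CCC2 | intermediate
10 | (3R,6E)-8-[(4-methoxybenzyl)oxy]-3,7-dimethyl-3-[(trimethylsilyl)oxy]oct-6-en-1-ol | OCC[C@](C)(O[Si](C)(C)C)CC/C=C(\C)COCc1ccc(OC)cc1 | intermediate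
11 | (3R,6E)-1-iodo-8-[(4-methoxybenzyl)oxy]-3,7-dimethyl-3-[(trimethylsilyl)oxy]oct-6-ene | ICC[C@](C)(O[Si](C)(C)C)CC/C=C(\C)COCc1ccc(OC)cc1 | intermediate
12 | bis[(3R,6E)-8-[(4-methoxybenzyl)oxy]-3,7-dimethyl-3-[(trimethylsilyl)oxy]oct-6-en-1-yl]zinc | [Zn](CC[C@](C)(O[Si](C)(C)C)CC/C=C(\C)COCc1ccc(OC)cc1)CC[C@](C)(O[Si](C)(C)C)CC/C=C(\C)COCc1ccc(OC)cc1 | intermediate
13 | (5E,7R,10R,13E)-15-[(4-methoxybenzyl)oxy]-6,10,14-trimethyl-1-(trimethylsilyl)-10-[(trimethylsilyl)oxy]pentadeca-5,13-dien-1-yn-7-ol | C[Si](C)(C)C#CCC/C=C(\C)[C@H](O)CC[C@](C)(O[Si](C)(C)C)CC/C=C(\C)COCc1ccc(OC)cc1 | intermediate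
14 | 7-O-tert-butyldimethylsilyl ether of 13 (ring positions: C12 OTBS, C1 OTMS) | C[Si](C)(C)C#CCC/C=C(\C)[C@H](O[Si](C)(C)C(C)(C)C)CC[C@](C)(O[Si](C)(C)C)CC/C=C(\C)COCc1ccc(OC)cc1 | intermediate
15 | (2E,6R,9R,10E)-9-[(tert-butyldimethylsilyl)oxy]-1-[(4-methoxybenzyl)oxy]-2,6,10-trimethylpentadeca-2,10-dien-14-yn-6-ol | C#CCC/C=C(\C)[C@H](O[Si](C)(C)C(C)(C)C)CC[C@](C)(O)CC/C=C(\C)COCc1ccc(OC)cc1 | intermediate
16 | formaldehyde (used as paraformaldehyde) | C=O | starting material
17 | dilithium salt of 15 (lithium acetylide, lithium tertiary alkoxide) | [Li]C#CCC/C=C(\C)[C@H](O[Si](C)(C)C(C)(C)C)CC[C@](C)(O[Li])CC/C=C(\C)COCc1ccc(OC)cc1 | intermediate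
18 | (6E,8R,11R,14E)-8-[(tert-butyldimethylsilyl)oxy]-16-[(4-methoxybenzyl)oxy]-7,11,15-trimethylhexadeca-6,14-dien-2-yne-1,11-diol | OCC#CCC/C=C(\C)[C@H](O[Si](C)(C)C(C)(C)C)CC[C@](C)(O)CC/C=C(\C)COCc1ccc(OC)cc1 | intermediate
19 | (2E,6R,9R,10E)-16-bromo-9-[(tert-butyldimethylsilyl)oxy]-1-[(4-methoxybenzyl)oxy]-2,6,10-trimethylhexadeca-2,10-dien-14-yn-6-ol | BrCC#CCC/C=C(\C)[C@H](O[Si](C)(C)C(C)(C)C)CC[C@](C)(O)CC/C=C(\C)COCc1ccc(OC)cc1 | intermediate
20 | (2E,6R,9R,10E)-16-bromo-9-[(tert-butyldimethylsilyl)oxy]-2,6,10-trimethylhexadeca-2,10-dien-14-yne-1,6-diol | BrCC#CCC/C=C(\C)[C@H](O[Si](C)(C)C(C)(C)C)CC[C@](C)(O)CC/C=C(\C)CO | intermediate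
21 | (3E,7R,10R,11E)-10-[(tert-butyldimethylsilyl)oxy]-3,7,11-trimethyl-1-oxacycloheptadeca-3,11-dien-15-yn-7-ol | O1CC#CCC/C=C(\C)[C@H](O[Si](C)(C)C(C)(C)C)CC[C@](C)(O)CC/C=C(\C)C1 | intermediate
22 | (1R,4S,5S,10E,12R)-12-[(tert-butyldimethylsilyl)oxy]-1,11-dimethyl-4-(prop-1-en-2-yl)cyclotetradec-10-en-6-yne-1,5-diol (target ring numbering) | C=C(C)[C@H]1[C@H](O)C#CCC/C=C(\C)[C@H](O[Si](C)(C)C(C)(C)C)CC[C@](C)(O)CC1 | intermediate
23 | sodium cyclic alkenyl(alkoxy)aluminate of 22: O5–Al–C7 five-membered chelate, two 2-methoxyethoxy ligands on Al (C1 hydroxyl drawn free; in the flask it is also held as an aluminium alkoxide) | [Na+].C=C(C)[C@H]1[C@@H]2O[Al-](OCCOC)(OCCOC)C(=C2)CC/C=C(\C)[C@H](O[Si](C)(C)C(C)(C)C)CC[C@](C)(O)CC1 | intermediate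
24 | (1R,4S,5S,6Z,10E,12R)-12-[(tert-butyldimethylsilyl)oxy]-7-iodo-1,11-dimethyl-4-(prop-1-en-2-yl)cyclotetradeca-6,10-diene-1,5-diol | C=C(C)[C@H]1[C@H](O)/C=C(\I)CC/C=C(\C)[C@H](O[Si](C)(C)C(C)(C)C)CC[C@](C)(O)CC1 | intermediate
25 | (1R,4S,5R,6E,10E,12R)-12-[(tert-butyldimethylsilyl)oxy]-1,7,11-trimethyl-4-(prop-1-en-2-yl)cyclotetradeca-6,10-diene-1,5-diol | C=C(C)[C@H]1[C@H](O)/C=C(\C)CC/C=C(\C)[C@H](O[Si](C)(C)C(C)(C)C)CC[C@](C)(O)CC1 | intermediate
26 | (1R,4S,5S,6S,7S,10E,12R)-12-[(tert-butyldimethylsilyl)oxy]-6,7-epoxy-1,7,11-trimethyl-4-(prop-1-en-2-yl)cyclotetradec-10-ene-1,5-diol | C=C(C)[C@H]1[C@H](O)[C@@H]2O[C@@]2(C)CC/C=C(\C)[C@H](O[Si](C)(C)C(C)(C)C)CC[C@](C)(O)CC1 | intermediate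
27 | (1R,4S,6R,7S,10E,12R)-12-[(tert-butyldimethylsilyl)oxy]-6,7-epoxy-1-hydroxy-1,7,11-trimethyl-4-(prop-1-en-2-yl)cyclotetradec-10-en-5-one | C=C(C)[C@H]1C(=O)[C@@H]2O[C@@]2(C)CC/C=C(\C)[C@H](O[Si](C)(C)C(C)(C)C)CC[C@](C)(O)CC1 | intermediate
28 | (1R,6R,7S,10E,12R)-12-[(tert-butyldimethylsilyl)oxy]-6,7-epoxy-1-hydroxy-1,7,11-trimethyl-4-(propan-2-ylidene)cyclotetradec-10-en-5-one | O[C@]1(C)CCC(=C(C)C)C(=O)[C@@H]2O[C@@]2(C)CC/C=C(\C)[C@H](O[Si](C)(C)C(C)(C)C)CC1 | intermediate
29 | 1-O-acetate of 28 (C12 TBS ether of the target) | CC(=O)O[C@]1(C)CCC(=C(C)C)C(=O)[C@@H]2O[C@@]2(C)CC/C=C(\C)[C@H](O[Si](C)(C)C(C)(C)C)CC1 | intermediate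
30 | CNP0404804.1, (1R,6R,7S,10E,12R)-1-acetoxy-6,7-epoxy-12-hydroxy-1,7,11-trimethyl-4-(propan-2-ylidene)cyclotetradec-10-en-5-one | CC(=O)O[C@]1(C)CCC(=C(C)C)C(=O)[C@@H]2O[C@@]2(C)CC/C=C(\C)[C@H](O)CC1 | target

## Step count and least certain steps

Total: 22 steps. Longest linear sequence: 20 steps (steps 3–22, from (R)-linalool); steps 1–2 make the enal.

**Step 15 (key step).** Most likely failure: incomplete discrimination between the two C5 hydrogens by the chiral amide in the presence of the C1 lithium alkoxide, which gives the C5 epimers in comparable amounts. Lesser risks are metalation at C16 (attack on the alkyne, allenyl carbinol) and a [1,2] shift on warming. Fallback, from 21 back to 22: rearrange 21 with n-butyllithium (THF, −78 °C), which is indifferent to the two hydrogens and should give the anti carbinols as a stereoisomer mixture F1. Oxidise the propargylic hydroxyl with MnO2 to the ynone F2. Set C5 by catalyst control with Noyori transfer hydrogenation (RuCl[(S,S)-TsDPEN](p-cymene), i-PrOH). This returns 22 together with its C4 epimer F3, and the two converge at 28 because C4 becomes trigonal in step 20.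

**Step 14.** Most likely failure: intermolecular etherification and base-induced decomposition of the propargylic bromide (1,4-elimination, allene formation) competing with the slow 17-membered closure. Fallback, from 18 back to 21, with the polarity reversed:
- cap the propargylic hydroxyl of 18 as the triethylsilyl ether F4 (TESCl, imidazole);
- free the allylic alcohol F5 with DDQ;
- convert it into the allylic chloride F6 (MsCl, LiCl, 2,6-lutidine);
- remove the primary TES group (PPTS, MeOH) to give the hydroxy chloride F7;
- close the ring with the magnesium alkoxide of the propargylic alcohol (EtMgBr, THF–HMPA, high dilution), which is weakly basic, to give 21.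

**Step 8.** Most likely failure: incomplete iodine–zinc exchange and an uncatalysed background addition that lowers the C12 selectivity, with only one of the two alkyl groups on zinc used. Fallback, from 11 and 4 back to 13: convert 11 into the alkyllithium (t-BuLi, Et2O, −78 °C) and add it to 4 to give the C12 epimer mixture F8. Oxidise with MnO2 to the enone F9. Reduce with (S)-Me-CBS/catecholborane, in which the α-methyl alkenyl group acts as the large substituent and 12R is expected, to return 13.

**Step 18.** Most likely failure: slow titanium-mediated oxygen transfer and eroded facial selectivity, because the C7 methyl is cis to the carbinol carbon and the ring restricts the reactive conformation. Fallback, from 25 back to 27, replacing reagent control by substrate control: Mitsunobu inversion of 25 (4-nitrobenzoic acid, PPh3, DIAD) gives the ester F10, and methanolysis (K2CO3, MeOH) gives the C5 epimer F11. Hydroxyl-directed epoxidation without tartrate (VO(acac)2 or Ti(OiPr)4, t-BuOOH) relies on 1,3-allylic strain against the C7 methyl and should give the threo epoxy alcohol F12 with the oxirane on the required face. Dess–Martin oxidation of F12 gives 27.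

**Step 20.** Most likely failure: the enolate-mediated olefin shift stops short of completion, or the base attacks the epoxy ketone before the shift is complete. Fallback, from 27 back to 28, with no new compound: cobalt–salen/phenylsilane hydrogen-atom-transfer isomerisation. This is a radical chain that moves a 1,1-disubstituted olefin to the more substituted position without forming an enolate.

## Further compounds

F1 | step 15 | mixture of C4/C5 stereoisomers of 22 from the achiral-base rearrangement | C=C(C)C1C(O)C#CCC/C=C(\C)[C@H](O[Si](C)(C)C(C)(C)C)CC[C@](C)(O)CC1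
F2 | step 15 | (1R,10E,12R)-12-[(tert-butyldimethylsilyl)oxy]-1-hydroxy-1,11-dimethyl-4-(prop-1-en-2-yl)cyclotetradec-10-en-6-yn-5-one (C4 mixed) | C=C(C)C1C(=O)C#CCC/C=C(\C)[C@H](O[Si](C)(C)C(C)(C)C)CC[C@](C)(O)CC1
F3 | step 15 | (4R,5S) C4 epimer of 22 | C=C(C)[C@@H]1[C@H](O)C#CCC/C=C(\C)[C@H](O[Si](C)(C)C(C)(C)C)CC[C@](C)(O)CC1
F4 | step 14 | 1-O-triethylsilyl ether of 18 | CC[Si](CC)(CC)OCC#CCC/C=C(\C)[C@H](O[Si](C)(C)C(C)(C)C)CC[C@](C)(O)CC/C=C(\C)COCc1ccc(OC)cc1
F5 | step 14 | allylic alcohol from F4 (O16 free, O5 TES) | CC[Si](CC)(CC)OCC#CCC/C=C(\C)[C@H](O[Si](C)(C)C(C)(C)C)CC[C@](C)(O)CC/C=C(\C)CO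
F6 | step 14 | allylic chloride from F5 (C16–Cl, O5 TES) | CC[Si](CC)(CC)OCC#CCC/C=C(\C)[C@H](O[Si](C)(C)C(C)(C)C)CC[C@](C)(O)CC/C=C(\C)CCl
F7 | step 14 | hydroxy chloride (C5–OH, C16–Cl, C1–OH, C12 OTBS) | OCC#CCC/C=C(\C)[C@H](O[Si](C)(C)C(C)(C)C)CC[C@](C)(O)CC/C=C(\C)CCl
F8 | step 8 | C12 epimer mixture of 13 | C[Si](C)(C)C#CCC/C=C(\C)C(O)CC[C@](C)(O[Si](C)(C)C)CC/C=C(\C)COCc1ccc(OC)cc1
F9 | step 8 | C12 ketone (enone) corresponding to 13 | C[Si](C)(C)C#CCC/C=C(\C)C(=O)CC[C@](C)(O[Si](C)(C)C)CC/C=C(\C)COCc1ccc(OC)cc1
F10 | step 18 | C5-inverted 4-nitrobenzoate of 25 | C=C(C)[C@H]1[C@@H](OC(=O)c2ccc(cc2)[N+](=O)[O-])/C=C(\C)CC/C=C(\C)[C@H](O[Si](C)(C)C(C)(C)C)CC[C@](C)(O)CC1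
F11 | step 18 | (4S,5S) C5 epimer of 25 | C=C(C)[C@H]1[C@@H](O)/C=C(\C)CC/C=C(\C)[C@H](O[Si](C)(C)C(C)(C)C)CC[C@](C)(O)CC1
F12 | step 18 | threo epoxy alcohol, C5 epimer of 26 | C=C(C)[C@H]1[C@@H](O)[C@@H]2O[C@@]2(C)CC/C=C(\C)[C@H](O[Si](C)(C)C(C)(C)C)CC[C@](C)(O)CC1
F0 | step 20 | none | none
A1 | alternative 1 | Darzens product, C12 TBS ether of the target (same constitution and configuration as 29) | CC(=O)O[C@]1(C)CCC(=C(C)C)C(=O)[C@@H]2O[C@@]2(C)CC/C=C(\C)[C@H](O[Si](C)(C)C(C)(C)C)CC1
A2 | alternative 1 | acyclic C6 chloromethyl ketone / C7 methyl ketone precursor | ClCC(=O)C(=C(C)C)CC[C@@](C)(OC(C)=O)CC[C@@H](O[Si](C)(C)C(C)(C)C)/C(C)=C/CCC(C)=O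
A3 | alternative 2 | 14-membered cycloalkyne propargylic alcohol | CC(=O)O[C@]1(C)CCC(=C(C)C)C(=O)[C@@H]2O[C@@]2(C)CCC#C[C@H](O)CC1
A4 | alternative 2 | acyclic bis(methyl-capped) diyne | CC#C[C@H](O)CC[C@](C)(OC(C)=O)CCC(=C(C)C)C(=O)[C@@H]1O[C@@]1(C)CCC#CC
A5 | alternative 3 | 14-membered epoxide with C5 TES ether and C12 TBS ether | CC(=O)O[C@]1(C)CCC(=C(C)C)[C@H](O[Si](CC)(CC)CC)[C@@H]2O[C@@]2(C)CC/C=C(\C)[C@H](O[Si](C)(C)C(C)(C)C)CC1
A6 | alternative 3 | acyclic vinyl / alkenyl bromide precursor | C=C[C@@](C)(OC(C)=O)CC[C@@H](O[Si](C)(C)C(C)(C)C)/C(C)=C/CC[C@]1(C)O[C@H]1[C@@H](O[Si](CC)(CC)CC)C(Br)=C(C)C
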